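**Retrosynthetic overview**

1. Target ⇒ (acylation, Luche reduction) bicyclic 3‑keto‑Δ4 enone that already carries the C‑7 acrylate and C‑8 acetate.
2. Enone ⇒ its 3,5‑dienol silyl ether ⇒ acyclic dienyne: one tandem ring‑closing dienyne metathesis closes ring B (C5=C6) and then ring A (C3=C4) in the same operation.
3. Dienyne ⇒ catalyst‑controlled syn 2‑(methoxycarbonyl)allylation (C7–C8 bond, both centres) of a keto aldehyde with a (Z)‑2‑(bromomethyl)penta‑2,4‑dienoate made from acrolein and methyl acrylate.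
4. Keto aldehyde ⇒ ozonolysis of a 4‑methyl‑4‑propynylcyclohexene ⇒ enantioselective Diels–Alder reaction of isoprene with methacrolein (sets C‑10).
5. Ring order: temporary cyclohexene (made in step 1, cut open in step 4) → ring B → ring A, the last two in one flask.

Assumption: atom labels C‑1 to C‑15 follow eudesmane numbering of the target (C‑3 isobutyrate, C‑4 vinylic methyl, C‑7 acrylate, C‑8 acetate, C‑10 angular methyl; target = 3S,7R,8R,10R), and each chiral catalyst is used as the enantiomer that delivers the configuration drawn (if the named antipode gives the opposite sense, its mirror image is taken).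

**Route**

Step 1
Reactants: 1 isoprene (2‑methylbuta‑1,3‑diene); 2 methacrolein (2‑methylprop‑2‑enal)
Product: 3 (1R)‑1,4‑dimethylcyclohex‑3‑ene‑1‑carbaldehyde
Conditions: (R)‑o‑tolyl‑CBS oxazaborolidine·Tf2NH (10 mol %), CH2Cl2, −78 → −40 °C
Reagents that add atoms: none
Why: Enantioselective Lewis‑acid‑catalysed Diels–Alder reaction in which the 2‑substituted diene gives the "para" adduct and the chiral oxazaborolidinium ion shields one face of the bound s‑trans enal, so the quaternary carbon (future C‑10) is formed as R.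

Step 2
Reactants: 3 (1R)‑1,4‑dimethylcyclohex‑3‑ene‑1‑carbaldehyde
Product: 4 (4R)‑4‑(2,2‑dibromoethenyl)‑1,4‑dimethylcyclohex‑1‑ene
Conditions: CBr4, PPh3, CH2Cl2, 0 °C
Reagents that add atoms: carbon tetrabromide, BrC(Br)(Br)Br
Why: Corey–Fuchs (Ramirez) dibromo‑olefination of a non‑enolisable aldehyde, which leaves the quaternary centre and the ring alkene untouched.

Step 3
Reactants: 4 (4R)‑4‑(2,2‑dibromoethenyl)‑1,4‑dimethylcyclohex‑1‑ene
Product: 6 (4R)‑1,4‑dimethyl‑4‑(prop‑1‑yn‑1‑yl)cyclohex‑1‑ene, via lithium acetylide 5 (not isolated)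
Conditions: n‑BuLi (2.2 equiv), THF, −78 → 0 °C; then MeI, 0 °C → rt
Reagents that add atoms: iodomethane, CI
Why: Second stage of the Corey–Fuchs alkyne synthesis (Li/Br exchange, Fritsch–Buttenberg–Wiechell shift, deprotonation) followed by C‑methylation of the acetylide, which installs C‑4/C‑15 without touching the stereocentre.

Step 4
Reactants: 6 (4R)‑1,4‑dimethyl‑4‑(prop‑1‑yn‑1‑yl)cyclohex‑1‑ene
Product: 7 (3R)‑3‑methyl‑6‑oxo‑3‑(prop‑1‑yn‑1‑yl)heptanal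
Conditions: O3, CH2Cl2, −78 °C (Sudan Red 7B end point); then Me2S, −78 °C → rt
Reagents that add atoms: ozone, [O-][O+]=O
Why: Ozonolysis with reductive work‑up, in which the electron‑rich trisubstituted alkene reacts far faster than the internal alkyne and unmasks the C‑8 aldehyde and the C‑3 methyl ketone.

Step 5
Reactants: 8 acrolein (prop‑2‑enal); 9 methyl acrylate
Product: 10 methyl 3‑hydroxy‑2‑methylidenepent‑4‑enoate (racemic)
Conditions: DABCO (20 mol %), 1,4‑dioxane/H2O, rt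
Reagents that add atoms: none
Why: Morita–Baylis–Hillman reaction; the carbinol centre is racemic and is destroyed in the next step.

Step 6
Reactants: 10 methyl 3‑hydroxy‑2‑methylidenepent‑4‑enoate
Product: 11 methyl (2Z)‑2‑(bromomethyl)penta‑2,4‑dienoate
Conditions: NBS, Me2S, CH2Cl2, 0 °C → rt
Reagents that add atoms: N‑bromosuccinimide, O=C1CCC(=O)N1Br
Why: Corey–Kim‑type bromination with SN2′ allylic transposition, which gives the conjugated dienoate with the vinyl group trans to the ester (2Z) as the thermodynamically preferred isomer.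

Step 7
Reactants: 7 (3R)‑3‑methyl‑6‑oxo‑3‑(prop‑1‑yn‑1‑yl)heptanal; 11 methyl (2Z)‑2‑(bromomethyl)penta‑2,4‑dienoate
Product: 13 methyl (3R,4R,6R)‑3‑ethenyl‑4‑hydroxy‑6‑methyl‑2‑methylidene‑9‑oxo‑6‑(prop‑1‑yn‑1‑yl)decanoate, via TMS ether 12 (not isolated)
Conditions: CrCl2 (10 mol %), (S,S)‑tBu carbazole–bis(oxazoline) ligand (12 mol %), Mn, TMSCl, i‑Pr2NEt, THF, 0 °C → rt; then 1 M HCl, THF, 0 °C, 10 min
Reagents that add atoms: none
Why: Catalytic asymmetric Nozaki–Hiyama–Kishi‑type 2‑(alkoxycarbonyl)allylation that is selective for the aldehyde over the ketone, in which the allylchromium (vinyl cis to CH2Cr) reacts at its γ‑carbon through a chair transition state to give the syn C‑7/C‑8 pair and the ligand directs attack to the Si face of the aldehyde (8R, hence 7R).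

Step 8
Reactants: 13 methyl (3R,4R,6R)‑3‑ethenyl‑4‑hydroxy‑6‑methyl‑2‑methylidene‑9‑oxo‑6‑(prop‑1‑yn‑1‑yl)decanoate
Product: 14 methyl (3R,4R,6R)‑4‑(acetyloxy)‑3‑ethenyl‑6‑methyl‑2‑methylidene‑9‑oxo‑6‑(prop‑1‑yn‑1‑yl)decanoate
Conditions: Ac2O, pyridine, DMAP (cat.), CH2Cl2, 0 °C
Reagents that add atoms: acetic anhydride, CC(=O)OC(C)=O
Why: DMAP‑catalysed O‑acetylation with retention at C‑8, done at once so that the γ‑hydroxy ester cannot lactonise.

Step 9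
Reactants: 14 methyl (3R,4R,6R)‑4‑(acetyloxy)‑3‑ethenyl‑6‑methyl‑2‑methylidene‑9‑oxo‑6‑(prop‑1‑yn‑1‑yl)decanoate
Product: 16 methyl (3R,4R,6R)‑4‑(acetyloxy)‑3‑ethenyl‑6‑methyl‑2‑methylidene‑6‑(prop‑1‑yn‑1‑yl)‑9‑[(trimethylsilyl)oxy]dec‑9‑enoate, via lithium enolate 15 (not isolated)
Conditions: LDA (1.05 equiv) added to 14 + TMSCl (3 equiv), THF, −78 °C; pentane/NaHCO3 work‑up, crude used directly
Reagents that add atoms: chlorotrimethylsilane, C[Si](C)(C)Cl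
Why: Kinetic deprotonation of the methyl ketone at its CH3 group with in‑situ silyl trapping (Corey internal quench), which is faster than deprotonation of the less acidic acetate or addition to the hindered acrylate and gives the terminal silyl enol ether without touching any stereocentre.

Step 10
Reactants: 16 methyl (3R,4R,6R)‑4‑(acetyloxy)‑3‑ethenyl‑6‑methyl‑2‑methylidene‑6‑(prop‑1‑yn‑1‑yl)‑9‑[(trimethylsilyl)oxy]dec‑9‑enoate
Product: 18 methyl 2‑[(2R,3R,4aR)‑3‑(acetyloxy)‑4a,8‑dimethyl‑7‑oxo‑1,2,3,4,4a,5,6,7‑octahydronaphthalen‑2‑yl]prop‑2‑enoate, via silyl dienol ether 17 (not isolated)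
Conditions: Stewart–Grubbs catalyst (o‑tolyl‑NHC Hoveyda type, 10–15 mol %), 1,4‑benzoquinone (20 mol %), PhMe (5 mM), 80–100 °C, Ar sparge; then 1 M HCl, THF, 0 °C → rt
Reagents that add atoms: none
Why: Proposed new method: a tandem ring‑closing dienyne metathesis terminated by a silyl enol ether, in which the Ru carbene loads at the only monosubstituted alkene (C‑6 vinyl), adds 6‑exo to the propynyl group to close ring B and leave a vinylcarbene at C‑4, and this carbene closes ring A onto the 1,1‑disubstituted silyl enol ether to give the 3,5‑dienol ether that acid hydrolyses in the same flask to the conjugated enone, with C‑7, C‑8 and C‑10 as spectators; the closest known chemistry is Grubbs‑type dienyne RCM to fused bicyclic 1,3‑dienes combined with RCM of silyl enol ethers and of tetrasubstituted olefins by o‑tolyl‑NHC ruthenium catalysts.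

Step 11
Reactants: 18 methyl 2‑[(2R,3R,4aR)‑3‑(acetyloxy)‑4a,8‑dimethyl‑7‑oxo‑1,2,3,4,4a,5,6,7‑octahydronaphthalen‑2‑yl]prop‑2‑enoate
Product: 19 methyl 2‑[(2R,3R,4aR,7S)‑3‑(acetyloxy)‑7‑hydroxy‑4a,8‑dimethyl‑1,2,3,4,4a,5,6,7‑octahydronaphthalen‑2‑yl]prop‑2‑enoate
Conditions: NaBH4, CeCl3·7H2O, MeOH, −78 → −40 °C
Reagents that add atoms: none
Why: Luche 1,2‑reduction of the enone (acrylate and acetate are inert at low temperature), in which hydride is delivered axially on the α face, anti to the angular methyl, to give the pseudo‑equatorial 3β alcohol (3S) as in steroidal 4‑en‑3‑ones.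

Step 12
Reactants: 19 methyl 2‑[(2R,3R,4aR,7S)‑3‑(acetyloxy)‑7‑hydroxy‑4a,8‑dimethyl‑1,2,3,4,4a,5,6,7‑octahydronaphthalen‑2‑yl]prop‑2‑enoate
Product: 20 methyl 2‑[(2R,3R,4aR,7S)‑3‑(acetyloxy)‑4a,8‑dimethyl‑7‑[(2‑methylpropanoyl)oxy]‑1,2,3,4,4a,5,6,7‑octahydronaphthalen‑2‑yl]prop‑2‑enoate
Conditions: (i‑PrCO)2O, Et3N, DMAP (cat.), CH2Cl2, 0 °C → rt
Reagents that add atoms: 2‑methylpropanoic anhydride, CC(C)C(=O)OC(=O)C(C)C
Why: DMAP‑catalysed acylation of the allylic alcohol at oxygen, with retention at C‑3, gives the target.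

**Compound list**

1 | isoprene (2‑methylbuta‑1,3‑diene) | C=CC(C)=C | starting material
2 | methacrolein (2‑methylprop‑2‑enal) | C=C(C)C=O | starting material
3 | (1R)‑1,4‑dimethylcyclohex‑3‑ene‑1‑carbaldehyde | O=C[C@@]1(C)CC=C(C)CC1 | intermediate
4 | (4R)‑4‑(2,2‑dibromoethenyl)‑1,4‑dimethylcyclohex‑1‑ene | BrC(Br)=C[C@@]1(C)CC=C(C)CC1 | intermediate
5 | lithium 2‑[(1R)‑1,4‑dimethylcyclohex‑3‑en‑1‑yl]ethyn‑1‑ide (not isolated) | [Li]C#C[C@@]1(C)CC=C(C)CC1 | intermediate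
6 | (4R)‑1,4‑dimethyl‑4‑(prop‑1‑yn‑1‑yl)cyclohex‑1‑ene | CC#C[C@@]1(C)CC=C(C)CC1 | intermediate
7 | (3R)‑3‑methyl‑6‑oxo‑3‑(prop‑1‑yn‑1‑yl)heptanal | CC#C[C@@](CCC(C)=O)(C)CC=O | intermediate
8 | acrolein (prop‑2‑enal) | C=CC=O | starting material
9 | methyl acrylate | C=CC(=O)OC | starting material
10 | methyl 3‑hydroxy‑2‑methylidenepent‑4‑enoate (racemic) | C=CC(O)C(=C)C(=O)OC | intermediate
11 | methyl (2Z)‑2‑(bromomethyl)penta‑2,4‑dienoate | C=C/C=C(\CBr)C(=O)OC | intermediate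
12 | methyl (3R,4R,6R)‑3‑ethenyl‑6‑methyl‑2‑methylidene‑9‑oxo‑6‑(prop‑1‑yn‑1‑yl)‑4‑[(trimethylsilyl)oxy]decanoate (not isolated) | C=C(C(=O)OC)[C@@H](C=C)[C@H](O[Si](C)(C)C)C[C@](C)(C#CC)CCC(C)=O | intermediate
13 | methyl (3R,4R,6R)‑3‑ethenyl‑4‑hydroxy‑6‑methyl‑2‑methylidene‑9‑oxo‑6‑(prop‑1‑yn‑1‑yl)decanoate | C=C(C(=O)OC)[C@@H](C=C)[C@H](O)C[C@](C)(C#CC)CCC(C)=O | intermediate
14 | methyl (3R,4R,6R)‑4‑(acetyloxy)‑3‑ethenyl‑6‑methyl‑2‑methylidene‑9‑oxo‑6‑(prop‑1‑yn‑1‑yl)decanoate | C=C(C(=O)OC)[C@@H](C=C)[C@H](OC(C)=O)C[C@](C)(C#CC)CCC(C)=O | intermediate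
15 | lithium enolate of 14 (C9–C10 enolate, not isolated) | C=C(C(=O)OC)[C@@H](C=C)[C@H](OC(C)=O)C[C@](C)(C#CC)CCC(=C)O[Li] | intermediate
16 | methyl (3R,4R,6R)‑4‑(acetyloxy)‑3‑ethenyl‑6‑methyl‑2‑methylidene‑6‑(prop‑1‑yn‑1‑yl)‑9‑[(trimethylsilyl)oxy]dec‑9‑enoate | C=C(C(=O)OC)[C@@H](C=C)[C@H](OC(C)=O)C[C@](C)(C#CC)CCC(=C)O[Si](C)(C)C | intermediate
17 | methyl 2‑[(2R,3R,4aR)‑3‑(acetyloxy)‑4a,8‑dimethyl‑7‑[(trimethylsilyl)oxy]‑2,3,4,4a,5,6‑hexahydronaphthalen‑2‑yl]prop‑2‑enoate (not isolated) | C=C(C(=O)OC)[C@H]1C=C2C(C)=C(O[Si](C)(C)C)CC[C@]2(C)C[C@H]1OC(C)=O | intermediate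
18 | methyl 2‑[(2R,3R,4aR)‑3‑(acetyloxy)‑4a,8‑dimethyl‑7‑oxo‑1,2,3,4,4a,5,6,7‑octahydronaphthalen‑2‑yl]prop‑2‑enoate | C=C(C(=O)OC)[C@H]1CC2=C(C)C(=O)CC[C@]2(C)C[C@H]1OC(C)=O | intermediate
19 | methyl 2‑[(2R,3R,4aR,7S)‑3‑(acetyloxy)‑7‑hydroxy‑4a,8‑dimethyl‑1,2,3,4,4a,5,6,7‑octahydronaphthalen‑2‑yl]prop‑2‑enoate | C=C(C(=O)OC)[C@H]1CC2=C(C)[C@@H](O)CC[C@]2(C)C[C@H]1OC(C)=O | intermediate
20 | methyl 2‑[(2R,3R,4aR,7S)‑3‑(acetyloxy)‑4a,8‑dimethyl‑7‑[(2‑methylpropanoyl)oxy]‑1,2,3,4,4a,5,6,7‑octahydronaphthalen‑2‑yl]prop‑2‑enoate (CNP0127901.1) | C=C(C(=O)OC)[C@H]1CC2=C(C)[C@@H](OC(=O)C(C)C)CC[C@]2(C)C[C@H]1OC(C)=O | target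

**Step count**

Total steps: 12. Longest linear sequence: 10 (steps 1–4, then 7–12); steps 5–6 make the second fragment.

**Three steps most likely to fail, with fallbacks**

Step 10 is the riskiest. The second closure has to make a tetrasubstituted, oxygen‑bearing double bond from a hindered vinylcarbene and a 1,1‑disubstituted enol ether, and it may stop at the monocyclic triene. The fallback sets out from the acetylide 5 and returns at 18. It removes the methyl group from the alkyne so that ring A closes to a trisubstituted dienol ether, and brings in C‑15 afterwards.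
- Quenching 5 with NH4Cl instead of MeI gives (4R)‑4‑ethynyl‑1,4‑dimethylcyclohex‑1‑ene F1, and ozonolysis as before gives (3R)‑3‑ethynyl‑3‑methyl‑6‑oxoheptanal F2.
- The same chromium‑catalysed allylation with 11 passes through the silyl ether methyl (3R,4R,6R)‑3‑ethenyl‑6‑ethynyl‑6‑methyl‑2‑methylidene‑9‑oxo‑4‑[(trimethylsilyl)oxy]decanoate F3 to the alcohol methyl (3R,4R,6R)‑3‑ethenyl‑6‑ethynyl‑4‑hydroxy‑6‑methyl‑2‑methylidene‑9‑oxodecanoate F4.
- Acetylation gives methyl (3R,4R,6R)‑4‑(acetyloxy)‑3‑ethenyl‑6‑ethynyl‑6‑methyl‑2‑methylidene‑9‑oxodecanoate F5. LDA (1.0 equiv, the ketone CH3 being more acidic than the alkyne C–H) with TMSCl gives, through its lithium enolate F6, the enol ether methyl (3R,4R,6R)‑4‑(acetyloxy)‑3‑ethenyl‑6‑ethynyl‑6‑methyl‑2‑methylidene‑9‑[(trimethylsilyl)oxy]dec‑9‑enoate F7.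
- Ruthenium dienyne metathesis of F7 gives the bicyclic dienol ether methyl 2‑[(2R,3R,4aR)‑3‑(acetyloxy)‑4a‑methyl‑7‑[(trimethylsilyl)oxy]‑2,3,4,4a,5,6‑hexahydronaphthalen‑2‑yl]prop‑2‑enoate F8.
- Instead of hydrolysis, anhydrous benzyltrimethylammonium fluoride releases the benzyltrimethylammonium dienolate of the C‑4‑unsubstituted enone F9. MeI alkylates it at the α‑carbon (C‑4) to the β,γ‑unsaturated ketone methyl 2‑[(2R,3R,4aR)‑3‑(acetyloxy)‑4a,8‑dimethyl‑7‑oxo‑2,3,4,4a,5,6,7,8‑octahydronaphthalen‑2‑yl]prop‑2‑enoate F10, and brief HCl in THF moves the double bond into conjugation to give 18.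

Step 9 is the next risk, because the acetate and the acrylate may not survive the amide base. The fallback sets out from 12 and returns at 18. It carries O‑8 as its silyl ether through the enolisation and the metathesis, and acetylates last.
- Compound 12 is kept by a bicarbonate work‑up in step 7. LDA/TMSCl converts it, through the lithium enolate of 12 F11, into the bis‑silyl dienyne methyl (3R,4R,6R)‑3‑ethenyl‑6‑methyl‑2‑methylidene‑6‑(prop‑1‑yn‑1‑yl)‑4,9‑bis[(trimethylsilyl)oxy]dec‑9‑enoate F12.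
- The dienyne metathesis gives methyl 2‑[(2R,3R,4aR)‑4a,8‑dimethyl‑3,7‑bis[(trimethylsilyl)oxy]‑2,3,4,4a,5,6‑hexahydronaphthalen‑2‑yl]prop‑2‑enoate F13.
- Pyridine‑buffered HF·pyridine removes both silyl groups to give the hydroxy enone methyl 2‑[(2R,3R,4aR)‑3‑hydroxy‑4a,8‑dimethyl‑7‑oxo‑1,2,3,4,4a,5,6,7‑octahydronaphthalen‑2‑yl]prop‑2‑enoate F14, which is acetylated immediately (Ac2O, DMAP) to 18.

Step 7 is the third risk: the facial control by the chromium catalyst with this vinyl‑substituted bromide is untested, C‑10 gives no help, and the product can lactonise. The fallback sets out from 11 and returns at 13. It replaces the chromium reagent by a configurationally defined allylboronate and an organocatalyst.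
- Pd‑catalysed borylation of 11 with B2pin2 gives methyl (2E)‑2‑[(4,4,5,5‑tetramethyl‑1,3,2‑dioxaborolan‑2‑yl)methyl]penta‑2,4‑dienoate F15, in which the vinyl group is still cis to the CH2B group.
- Allylboration of 7 under a chiral BINOL‑phosphoric acid (TRIP type), through the closed six‑membered transition state, gives the syn adduct as its borate methyl (3R,4R,6R)‑3‑ethenyl‑6‑methyl‑2‑methylidene‑9‑oxo‑6‑(prop‑1‑yn‑1‑yl)‑4‑[(4,4,5,5‑tetramethyl‑1,3,2‑dioxaborolan‑2‑yl)oxy]decanoate F16.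
- A neutral aqueous work‑up hydrolyses the borate to 13.

**Further compounds**

F1 | step 10 | (4R)‑4‑ethynyl‑1,4‑dimethylcyclohex‑1‑ene | C#C[C@@]1(C)CC=C(C)CC1
F2 | step 10 | (3R)‑3‑ethynyl‑3‑methyl‑6‑oxoheptanal | C#C[C@@](CCC(C)=O)(C)CC=O
F3 | step 10 | methyl (3R,4R,6R)‑3‑ethenyl‑6‑ethynyl‑6‑methyl‑2‑methylidene‑9‑oxo‑4‑[(trimethylsilyl)oxy]decanoate | C=C(C(=O)OC)[C@@H](C=C)[C@H](O[Si](C)(C)C)C[C@](C)(C#C)CCC(C)=O
F4 | step 10 | methyl (3R,4R,6R)‑3‑ethenyl‑6‑ethynyl‑4‑hydroxy‑6‑methyl‑2‑methylidene‑9‑oxodecanoate | C=C(C(=O)OC)[C@@H](C=C)[C@H](O)C[C@](C)(C#C)CCC(C)=O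
F5 | step 10 | methyl (3R,4R,6R)‑4‑(acetyloxy)‑3‑ethenyl‑6‑ethynyl‑6‑methyl‑2‑methylidene‑9‑oxodecanoate | C=C(C(=O)OC)[C@@H](C=C)[C@H](OC(C)=O)C[C@](C)(C#C)CCC(C)=O
F6 | step 10 | lithium enolate of F5 (C9–C10 enolate) | C=C(C(=O)OC)[C@@H](C=C)[C@H](OC(C)=O)C[C@](C)(C#C)CCC(=C)O[Li]
F7 | step 10 | methyl (3R,4R,6R)‑4‑(acetyloxy)‑3‑ethenyl‑6‑ethynyl‑6‑methyl‑2‑methylidene‑9‑[(trimethylsilyl)oxy]dec‑9‑enoate | C=C(C(=O)OC)[C@@H](C=C)[C@H](OC(C)=O)C[C@](C)(C#C)CCC(=C)O[Si](C)(C)C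
F8 | step 10 | methyl 2‑[(2R,3R,4aR)‑3‑(acetyloxy)‑4a‑methyl‑7‑[(trimethylsilyl)oxy]‑2,3,4,4a,5,6‑hexahydronaphthalen‑2‑yl]prop‑2‑enoate | C=C(C(=O)OC)[C@H]1C=C2C=C(O[Si](C)(C)C)CC[C@]2(C)C[C@H]1OC(C)=O
F9 | step 10 | benzyltrimethylammonium dienolate of the C‑4‑unsubstituted enone | C=C(C(=O)OC)[C@H]1C=C2C=C([O-])CC[C@]2(C)C[C@H]1OC(C)=O.C[N+](C)(C)Cc1ccccc1
F10 | step 10 | methyl 2‑[(2R,3R,4aR)‑3‑(acetyloxy)‑4a,8‑dimethyl‑7‑oxo‑2,3,4,4a,5,6,7,8‑octahydronaphthalen‑2‑yl]prop‑2‑enoate (C‑8 epimers) | C=C(C(=O)OC)[C@H]1C=C2C(C)C(=O)CC[C@]2(C)C[C@H]1OC(C)=O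
F11 | step 9 | lithium enolate of 12 (C9–C10 enolate) | C=C(C(=O)OC)[C@@H](C=C)[C@H](O[Si](C)(C)C)C[C@](C)(C#CC)CCC(=C)O[Li]
F12 | step 9 | methyl (3R,4R,6R)‑3‑ethenyl‑6‑methyl‑2‑methylidene‑6‑(prop‑1‑yn‑1‑yl)‑4,9‑bis[(trimethylsilyl)oxy]dec‑9‑enoate | C=C(C(=O)OC)[C@@H](C=C)[C@H](O[Si](C)(C)C)C[C@](C)(C#CC)CCC(=C)O[Si](C)(C)C
F13 | step 9 | methyl 2‑[(2R,3R,4aR)‑4a,8‑dimethyl‑3,7‑bis[(trimethylsilyl)oxy]‑2,3,4,4a,5,6‑hexahydronaphthalen‑2‑yl]prop‑2‑enoate | C=C(C(=O)OC)[C@H]1C=C2C(C)=C(O[Si](C)(C)C)CC[C@]2(C)C[C@H]1O[Si](C)(C)C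
F14 | step 9 | methyl 2‑[(2R,3R,4aR)‑3‑hydroxy‑4a,8‑dimethyl‑7‑oxo‑1,2,3,4,4a,5,6,7‑octahydronaphthalen‑2‑yl]prop‑2‑enoate | C=C(C(=O)OC)[C@H]1CC2=C(C)C(=O)CC[C@]2(C)C[C@H]1O
F15 | step 7 | methyl (2E)‑2‑[(4,4,5,5‑tetramethyl‑1,3,2‑dioxaborolan‑2‑yl)methyl]penta‑2,4‑dienoate | C=C/C=C(\CB1OC(C)(C)C(C)(C)O1)C(=O)OC
F16 | step 7 | methyl (3R,4R,6R)‑3‑ethenyl‑6‑methyl‑2‑methylidene‑9‑oxo‑6‑(prop‑1‑yn‑1‑yl)‑4‑[(4,4,5,5‑tetramethyl‑1,3,2‑dioxaborolan‑2‑yl)oxy]decanoate | C=C(C(=O)OC)[C@@H](C=C)[C@H](OB1OC(C)(C)C(C)(C)O1)C[C@](C)(C#CC)CCC(C)=O
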